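**Retrosynthetic overview**

1. Target ⇒ protected benzophenone by removal of four MOM groups and a C6 silyl blocking group. The aryl–C(=O) bond at C8 of the chromene comes from C8 lithiation and addition to the ring-A aldehyde, then oxidation.
2. Ring-A aldehyde ⇒ 3,5-dihydroxybenzaldehyde by MOM protection, C2 bromination and Stille prenylation.
3. Chromene ⇒ 3,5-bis(MOM-oxy)benzyne + 3-methylbut-2-enal. Formal [2+2] gives a 2H-benzoxete (O1, C4, C4a, C8a); 4π opening and oxa-6π closure insert C3 and C2, so the four-membered ring becomes the pyran.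
4. Enabling feature: the pyran ring O1–C2(Me2)–C3=C4–C4a=C8a is the valence isomer of a vinyl o-quinone methide, and the C4a/C8a pair carries an oxygen on one flank only (C5–O), which fixes the direction of aryne attack.
5. Ring order: ring A (commercial arene), ring B (phloroglucinol), oxete, then pyran in the key step.

Key step: step 6

Remark: the target has no stereocentre and no stereogenic double bond; it is achiral, so the route is planned for the constitution given.

**Route**

Step 1
Reactants: 1 phloroglucinol (benzene-1,3,5-triol)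
Product: 2 3,5-bis(methoxymethoxy)phenol
Conditions: MOMCl (2.0 equiv), i-Pr2NEt, DMF, 0 °C → rt; chromatography
Reagents that add atoms: chloromethyl methyl ether (MOMCl), COCCl
Why: Williamson-type O-alkylation of the C3-symmetric triol is statistical, so two equivalents of MOMCl should give the bis-ether as the main component, separable from mono- and tris-ethers, which can be recycled.

Step 2
Reactants: 2 3,5-bis(methoxymethoxy)phenol
Product: 3 3,5-bis(methoxymethoxy)phenyl N,N-diethylcarbamate
Conditions: NaH, THF, 0 °C; ClC(O)NEt2, rt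
Reagents that add atoms: N,N-diethylcarbamoyl chloride, CCN(CC)C(Cl)=O
Why: O-carbamoylation of the sodium phenoxide (acyl substitution) installs the strongest oxygen-based directing group for the metalation that follows.

Step 3
Reactants: 3 3,5-bis(methoxymethoxy)phenyl N,N-diethylcarbamate
Product: 5 3,5-bis(methoxymethoxy)-2-(trimethylsilyl)phenyl N,N-diethylcarbamate, via 2-lithio carbamate 4 (not isolated)
Conditions: s-BuLi, TMEDA, THF, −78 °C; TMSCl, −78 °C → rt
Reagents that add atoms: chlorotrimethylsilane (TMSCl), C[Si](C)(C)Cl
Why: Directed ortho-metalation should occur at C2 (equivalent to C6), the position flanked by the carbamate and an OMOM group, and silylation at −78 °C traps the aryllithium before an anionic ortho-Fries shift can set in.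

Step 4
Reactants: 5 3,5-bis(methoxymethoxy)-2-(trimethylsilyl)phenyl N,N-diethylcarbamate
Product: 6 3,5-bis(methoxymethoxy)-2-(trimethylsilyl)phenol
Conditions: LiAlH4, THF, 0 °C → reflux; aqueous NaOH work-up
Reagents that add atoms: none
Why: Hydride reduction of the carbamate carbonyl expels the phenoxide (reductive carbamate cleavage), while MOM acetals and the aryl–silicon bond are inert to LiAlH4.

Step 5
Reactants: 6 3,5-bis(methoxymethoxy)-2-(trimethylsilyl)phenol
Product: 7 3,5-bis(methoxymethoxy)-2-(trimethylsilyl)phenyl trifluoromethanesulfonate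
Conditions: Tf2O, pyridine, CH2Cl2, 0 °C
Reagents that add atoms: trifluoromethanesulfonic anhydride (Tf2O), O=S(=O)(OS(=O)(=O)C(F)(F)F)C(F)(F)F
Why: O-sulfonylation of the phenol gives the ortho-silylaryl triflate (Kobayashi-type aryne precursor) under basic conditions that leave the acetals and the C–Si bond alone.

Step 6
Reactants: 7 3,5-bis(methoxymethoxy)-2-(trimethylsilyl)phenyl trifluoromethanesulfonate; 8 3-methylbut-2-enal
Product: 12 5,7-bis(methoxymethoxy)-2,2-dimethyl-2H-chromene, via 3,5-bis(methoxymethoxy)benzyne 9 (not isolated), via 2H-benzoxete 10 (not isolated), via o-quinone methide 11 (not isolated)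
Conditions: CsF (3 equiv), 8 (5 equiv), MeCN, 25 → 40 °C, slow addition of 7
Reagents that add atoms: none
Why: Fluoride attacks silicon and triflate leaves to give aryne 9; the carbonyl oxygen of 8 adds to the aryne carbon remote from the flanking OMOM group, and the aryl anion formed next to that OMOM collapses onto the oxocarbenium carbon, a stepwise formal [2+2] that closes the four-membered 2H-benzoxete 10 (O1, C4, C4a, C8a). Thermal 4π-electrocyclic opening of the oxete gives the vinyl o-quinone methide 11, whose 1-oxatriene closes by oxa-6π-electrocyclisation to the 2H-pyran, so the four-membered ring grows by C3 and C2 and the arene is regained. The closest known reaction type is the annulation of arynes with α,β-unsaturated aldehydes to 2H-chromenes (benzyne with cinnamaldehyde) and the related insertion of arynes into the C=O bond of formamides. No stereocentre remains: the sp3 carbon of 10 is transient, only the Z-dienone closes, and the E isomer can return through 10. The step needs O-attack at C8a, which is secured by the single flanking alkoxy group at C5 (inductive aryne distortion; the other flank is C–H). It also needs the carbonyl [2+2] to win over ene or [4+2] modes and over capture of 11 by a second aryne, which excess enal, slow aryne release and the intramolecular 6π closure should secure.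

Step 7
Reactants: 12 5,7-bis(methoxymethoxy)-2,2-dimethyl-2H-chromene
Product: 14 5,7-bis(methoxymethoxy)-2,2-dimethyl-6-(trimethylsilyl)-2H-chromene, via 6-lithio chromene 13 (not isolated)
Conditions: n-BuLi, THF, −40 → 0 °C; TMSCl
Reagents that add atoms: chlorotrimethylsilane (TMSCl), C[Si](C)(C)Cl
Why: Directed ortho-metalation occurs at C6, the most acidic ring position because it lies between two OMOM groups, and silylation there blocks this site so that the next metalation can only go to C8.

Step 8
Reactants: 15 3,5-dihydroxybenzaldehyde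
Product: 16 3,5-bis(methoxymethoxy)benzaldehyde
Conditions: MOMCl (2.5 equiv), i-Pr2NEt, CH2Cl2, 0 °C → rt
Reagents that add atoms: chloromethyl methyl ether (MOMCl), COCCl
Why: Standard MOM protection of both phenols (Williamson-type O-alkylation) is compatible with the aldehyde.

Step 9
Reactants: 16 3,5-bis(methoxymethoxy)benzaldehyde
Product: 17 2-bromo-3,5-bis(methoxymethoxy)benzaldehyde
Conditions: NBS (1.0 equiv), MeCN, 0 °C → rt
Reagents that add atoms: N-bromosuccinimide (NBS), O=C1CCC(=O)N1Br
Why: Electrophilic aromatic bromination should go to C2 (equivalent to C6), para to one OMOM and ortho to the other, and not to the more hindered C4 between the two acetals, as known for 3,5-dialkoxybenzaldehydes.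

Step 10
Reactants: 17 2-bromo-3,5-bis(methoxymethoxy)benzaldehyde; 18 tributyl(3-methylbut-2-en-1-yl)stannane
Product: 19 3,5-bis(methoxymethoxy)-2-(3-methylbut-2-en-1-yl)benzaldehyde
Conditions: Pd(PPh3)4 (5 mol %), DMF, 100 °C
Reagents that add atoms: none
Why: Stille cross-coupling of the ortho-formyl aryl bromide with the prenylstannane should transfer the allyl group at its tin-bearing carbon and so give the linear 3-methylbut-2-enyl side chain.

Step 11
Reactants: 14 5,7-bis(methoxymethoxy)-2,2-dimethyl-6-(trimethylsilyl)-2H-chromene; 19 3,5-bis(methoxymethoxy)-2-(3-methylbut-2-en-1-yl)benzaldehyde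
Product: 21 [5,7-bis(methoxymethoxy)-2,2-dimethyl-6-(trimethylsilyl)-2H-chromen-8-yl][3,5-bis(methoxymethoxy)-2-(3-methylbut-2-en-1-yl)phenyl]methanol (racemic), via 8-lithio chromene 20 (not isolated)
Conditions: s-BuLi, TMEDA, THF, −78 → −40 °C; 19, −78 → 0 °C; sat. aq NH4Cl
Reagents that add atoms: none
Why: Directed ortho-metalation at C8, the only ring C–H left and flanked by the C7 OMOM group and the ring oxygen, gives the aryllithium, whose 1,2-addition to the aldehyde forms the carbinol as a racemate; this stereocentre is removed in step 12.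

Step 12
Reactants: 21 the diaryl carbinol of step 11
Product: 22 [5,7-bis(methoxymethoxy)-2,2-dimethyl-6-(trimethylsilyl)-2H-chromen-8-yl][3,5-bis(methoxymethoxy)-2-(3-methylbut-2-en-1-yl)phenyl]methanone
Conditions: Dess–Martin periodinane, NaHCO3, CH2Cl2, rt
Reagents that add atoms: none
Why: Dess–Martin oxidation of the doubly benzylic secondary alcohol gives the benzophenone under buffered conditions that leave the electron-rich alkenes, the acetals and the aryl silane alone.

Step 13
Reactants: 22 the protected benzophenone of step 12
Product: 23 (5,7-dihydroxy-2,2-dimethyl-2H-chromen-8-yl)[3,5-dihydroxy-2-(3-methylbut-2-en-1-yl)phenyl]methanone (target)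
Conditions: 3 M aq HCl, MeOH, 40 °C
Reagents that add atoms: none
Why: Acid-catalysed acetal exchange with methanol removes the four MOM groups, and the same medium should effect ipso-protodesilylation at C6, which is favoured because the protonated carbon is ortho to two oxygens and para to the pyran oxygen (β-silicon effect); no stereocentre is involved.

**Compound list**

1 | phloroglucinol | Oc1cc(O)cc(O)c1 | starting material
2 | 3,5-bis(methoxymethoxy)phenol | COCOc1cc(O)cc(OCOC)c1 | intermediate
3 | 3,5-bis(methoxymethoxy)phenyl N,N-diethylcarbamate | CCN(CC)C(=O)Oc1cc(OCOC)cc(OCOC)c1 | intermediate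
4 | 2-(diethylcarbamoyloxy)-4,6-bis(methoxymethoxy)phenyllithium | [Li]c1c(OC(=O)N(CC)CC)cc(OCOC)cc1OCOC | intermediate (not isolated)
5 | 3,5-bis(methoxymethoxy)-2-(trimethylsilyl)phenyl N,N-diethylcarbamate | CCN(CC)C(=O)Oc1cc(OCOC)cc(OCOC)c1[Si](C)(C)C | intermediate
6 | 3,5-bis(methoxymethoxy)-2-(trimethylsilyl)phenol | Oc1cc(OCOC)cc(OCOC)c1[Si](C)(C)C | intermediate
7 | 3,5-bis(methoxymethoxy)-2-(trimethylsilyl)phenyl trifluoromethanesulfonate | COCOc1cc(OCOC)c([Si](C)(C)C)c(OS(=O)(=O)C(F)(F)F)c1 | intermediate
8 | 3-methylbut-2-enal | CC(C)=CC=O | starting material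
9 | 3,5-bis(methoxymethoxy)benzyne | COCOC1=CC(OCOC)=CC#C1 | intermediate (not isolated)
10 | 3,5-bis(methoxymethoxy)-2-(2-methylprop-1-en-1-yl)-2H-benzo[b]oxete (racemic) | COCOc1cc(OCOC)c2C(C=C(C)C)Oc2c1 | intermediate (not isolated)
11 | (6Z)-3,5-bis(methoxymethoxy)-6-(3-methylbut-2-en-1-ylidene)cyclohexa-2,4-dien-1-one | O=C1C=C(OCOC)C=C(OCOC)/C1=C/C=C(C)C | intermediate (not isolated)
12 | 5,7-bis(methoxymethoxy)-2,2-dimethyl-2H-chromene | COCOc1cc(OCOC)c2C=CC(C)(C)Oc2c1 | intermediate
13 | 5,7-bis(methoxymethoxy)-2,2-dimethyl-2H-chromen-6-yllithium | COCOc1c([Li])c(OCOC)c2C=CC(C)(C)Oc2c1 | intermediate (not isolated)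
14 | 5,7-bis(methoxymethoxy)-2,2-dimethyl-6-(trimethylsilyl)-2H-chromene | COCOc1c([Si](C)(C)C)c(OCOC)c2C=CC(C)(C)Oc2c1 | intermediate
15 | 3,5-dihydroxybenzaldehyde | O=Cc1cc(O)cc(O)c1 | starting material
16 | 3,5-bis(methoxymethoxy)benzaldehyde | O=Cc1cc(OCOC)cc(OCOC)c1 | intermediate
17 | 2-bromo-3,5-bis(methoxymethoxy)benzaldehyde | O=Cc1cc(OCOC)cc(OCOC)c1Br | intermediate
18 | tributyl(3-methylbut-2-en-1-yl)stannane | CCCC[Sn](CCCC)(CCCC)CC=C(C)C | starting material
19 | 3,5-bis(methoxymethoxy)-2-(3-methylbut-2-en-1-yl)benzaldehyde | O=Cc1cc(OCOC)cc(OCOC)c1CC=C(C)C | intermediate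
20 | 5,7-bis(methoxymethoxy)-2,2-dimethyl-6-(trimethylsilyl)-2H-chromen-8-yllithium | COCOc1c([Si](C)(C)C)c(OCOC)c2C=CC(C)(C)Oc2c1[Li] | intermediate (not isolated)
21 | [5,7-bis(methoxymethoxy)-2,2-dimethyl-6-(trimethylsilyl)-2H-chromen-8-yl][3,5-bis(methoxymethoxy)-2-(3-methylbut-2-en-1-yl)phenyl]methanol (racemic) | COCOc1cc(OCOC)c(CC=C(C)C)c(C(O)c2c(OCOC)c([Si](C)(C)C)c(OCOC)c3C=CC(C)(C)Oc23)c1 | intermediate
22 | [5,7-bis(methoxymethoxy)-2,2-dimethyl-6-(trimethylsilyl)-2H-chromen-8-yl][3,5-bis(methoxymethoxy)-2-(3-methylbut-2-en-1-yl)phenyl]methanone | COCOc1cc(OCOC)c(CC=C(C)C)c(C(=O)c2c(OCOC)c([Si](C)(C)C)c(OCOC)c3C=CC(C)(C)Oc23)c1 | intermediate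
23 | (5,7-dihydroxy-2,2-dimethyl-2H-chromen-8-yl)[3,5-dihydroxy-2-(3-methylbut-2-en-1-yl)phenyl]methanone | CC(C)=CCc1c(O)cc(O)cc1C(=O)c1c(O)cc(O)c2c1OC(C)(C)C=C2 | target

**Step count**

Total step count: 13. Longest linear sequence: 10 steps (steps 1–7 and 11–13); steps 8–10 form the ring-A branch.

**Steps most likely to fail**

Step 6. The aryne may be consumed by pathways other than the carbonyl [2+2] (ene or [4+2] reaction with the enal, addition of a second aryne to the o-quinone methide), or fluoride-promoted self-condensation of the enal may outrun aryne release. The fallback sets out from phenol 2 and condenses it with enal 8 under ethylenediammonium diacetate catalysis in toluene at reflux. Knoevenagel-type ortho-C-alkylation and loss of water give the same o-quinone methide 11, which closes to chromene 12, where the route is rejoined; steps 2 to 5 then fall away. In this variant the four-membered oxete is bypassed and the pyran closes directly from the dienone. The fallback makes no new compound (F0).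

Step 11. The flanked aryllithium 20 may act as a base toward the benzylic–allylic CH2 of aldehyde 19 instead of adding, or addition to the ortho-substituted aldehyde may be too slow. The fallback changes the order of bond formation. Aryllithium 20, made from 14 as before, is added to the bromo aldehyde 17, which has no acidic side chain, to give [2-bromo-3,5-bis(methoxymethoxy)phenyl][5,7-bis(methoxymethoxy)-2,2-dimethyl-6-(trimethylsilyl)-2H-chromen-8-yl]methanol F1. Dess–Martin oxidation gives the corresponding bromo benzophenone F2. Stille coupling of F2 with stannane 18 (Pd(PPh3)4, DMF, 100 °C), helped by the ortho carbonyl group, then installs the prenyl group and comes back to the route at ketone 22.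

Step 13. In protic acid the o-prenylphenol of ring A can cyclise to a 2,2-dimethylchroman, and the chromene double bond can add methanol or HCl before the last acetal and the C–Si bond are cleaved. The fallback separates the two unmasking events and avoids Brønsted acid. From 22, fluoride-induced protodesilylation (TBAF, wet THF) gives [5,7-bis(methoxymethoxy)-2,2-dimethyl-2H-chromen-8-yl][3,5-bis(methoxymethoxy)-2-(3-methylbut-2-en-1-yl)phenyl]methanone F3. The four MOM ethers are then removed with ZnBr2 and n-PrSH in CH2Cl2 at 0 °C (Lewis acid-assisted thiol transacetalisation), which comes back at target 23.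

**Further compounds**

F0 | step 6 | none | none
F1 | step 11 | [2-bromo-3,5-bis(methoxymethoxy)phenyl][5,7-bis(methoxymethoxy)-2,2-dimethyl-6-(trimethylsilyl)-2H-chromen-8-yl]methanol (racemic) | COCOc1cc(OCOC)c(Br)c(C(O)c2c(OCOC)c([Si](C)(C)C)c(OCOC)c3C=CC(C)(C)Oc23)c1
F2 | step 11 | [2-bromo-3,5-bis(methoxymethoxy)phenyl][5,7-bis(methoxymethoxy)-2,2-dimethyl-6-(trimethylsilyl)-2H-chromen-8-yl]methanone | COCOc1cc(OCOC)c(Br)c(C(=O)c2c(OCOC)c([Si](C)(C)C)c(OCOC)c3C=CC(C)(C)Oc23)c1
F3 | step 13 | [5,7-bis(methoxymethoxy)-2,2-dimethyl-2H-chromen-8-yl][3,5-bis(methoxymethoxy)-2-(3-methylbut-2-en-1-yl)phenyl]methanone | COCOc1cc(OCOC)c(CC=C(C)C)c(C(=O)c2c(OCOC)cc(OCOC)c3C=CC(C)(C)Oc23)c1
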